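The route rests on cutting the 2,4-dibromophenyl ring at its C1–O bond and its neighbouring C2–Br bond. The ether oxygen on C1, the bromine on C2 and the second bromine on C4 (para to C1) mark this ring as 4-bromobenzyne that has accepted an aryloxide and a bromine across the triple bond. The other ring, 2,4-dibromo-6-methoxyphenoxide, has both ortho carbons and its para carbon substituted and can react only at oxygen. One operation therefore forms the diaryl ether and the ortho C–Br bond from 4-bromo-2-(trimethylsilyl)phenyl triflate, the dry cesium phenoxide and 1,2-dibromotetrachloroethane as bromine donor. Both rings are bought intact and no stereocentre exists.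

Key step: step 7

Remark on the chemistry: the structures of all planned intermediates were checked against the target and needed no correction; the target is achiral, so no descriptor has to be set.

Step 1
Reactants: 1 4-bromo-2-iodophenol
Product: 2 (4-bromo-2-iodophenoxy)trimethylsilane
Conditions: (Me3Si)2NH (0.7 equiv), THF, 65 °C; volatiles removed in vacuo, used crude
Reagents that add atoms: hexamethyldisilazane, C[Si](C)(C)N[Si](C)(C)C
Why: O-silylation of a phenol with hexamethyldisilazane gives only ammonia as by-product, so the moisture-sensitive silyl ether needs no aqueous work-up.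

Step 2
Reactants: 2 (4-bromo-2-iodophenoxy)trimethylsilane
Product: 5 4-bromo-2-(trimethylsilyl)phenol, via aryllithium 3 (not isolated), via lithium phenoxide 4 (not isolated)
Conditions: n-BuLi (1.0 equiv), THF/Et2O, −100 °C, then −78 °C; aq NH4Cl
Reagents that add atoms: none
Why: Iodine–lithium exchange is much faster than bromine–lithium exchange at −100 °C, and the ortho-lithiated aryl silyl ether then undergoes the 1,3 O-to-C silyl shift (retro-Brook rearrangement), driven by formation of the lithium phenoxide, with the aryl bromide left untouched.

Step 3
Reactants: 5 4-bromo-2-(trimethylsilyl)phenol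
Product: 6 4-bromo-2-(trimethylsilyl)phenyl trifluoromethanesulfonate
Conditions: Tf2O (1.2 equiv), pyridine (2 equiv), CH2Cl2, 0 °C
Reagents that add atoms: trifluoromethanesulfonic anhydride, O=S(=O)(OS(=O)(=O)C(F)(F)F)C(F)(F)F
Why: O-triflation of a phenol with triflic anhydride and pyridine, conditions to which the C–Si bond and the aryl bromide are inert.

Step 4
Reactants: 7 guaiacol (2-methoxyphenol)
Product: 8 4-bromo-2-methoxyphenol
Conditions: NBS (1.0 equiv), MeCN, 0 °C
Reagents that add atoms: N-bromosuccinimide, O=C1CCC(=O)N1Br
Why: Electrophilic aromatic bromination, in which the free hydroxyl is the stronger activator and directs bromine to its para carbon (C4).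

Step 5
Reactants: 8 4-bromo-2-methoxyphenol
Product: 9 2,4-dibromo-6-methoxyphenol
Conditions: NBS (1.05 equiv), i-Pr2NH (10 mol%), CH2Cl2, 0 °C to rt
Reagents that add atoms: N-bromosuccinimide, O=C1CCC(=O)N1Br
Why: Amine-catalysed ortho-bromination of a phenol, in which the N-bromoamine formed from NBS is hydrogen-bonded to the phenolic OH and delivers bromine to the adjacent C6, the para position being already occupied.

Step 6
Reactants: 9 2,4-dibromo-6-methoxyphenol
Product: 10 cesium 2,4-dibromo-6-methoxyphenoxide
Conditions: CsOH·H2O (1.00 equiv, titrated), MeOH, rt; evaporation; toluene azeotrope; 60 °C, high vacuum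
Reagents that add atoms: cesium hydroxide monohydrate, [Cs+].[OH-].O
Why: Acid–base reaction in which one equivalent of hydroxide fully deprotonates the acidic dibromophenol, after which water and methanol are removed by azeotroping and vacuum drying so that no proton source is carried into the key step.

Step 7
Reactants: 6 4-bromo-2-(trimethylsilyl)phenyl trifluoromethanesulfonate; 10 cesium 2,4-dibromo-6-methoxyphenoxide; 11 1,2-dibromo-1,1,2,2-tetrachloroethane
Product: 14 2,4-dibromo-1-(2,4-dibromo-6-methoxyphenoxy)benzene, via 4-bromobenzyne 12 (not isolated), via arylcesium 13 (not isolated)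
Conditions: CsF (3 equiv), 18-crown-6 (1 equiv), 10 (1.5 equiv), 11 (3 equiv), 4 Å MS, THF, 0 °C to rt; 6 added by syringe pump
Reagents that add atoms: 1,2-dibromo-1,1,2,2-tetrachloroethane 11, ClC(Cl)(Br)C(Cl)(Cl)Br
Why: Proposed new method: fluoride attacks the silicon of 6 and expels triflate, releasing 4-bromobenzyne 12 at low stationary concentration; the oxygen of 10 adds to the aryne carbon para to the ring bromine (the ether C–O bond), and the resulting arylcesium 13 takes bromine from 11 by halophilic attack (the ortho C–Br bond), 11 collapsing to tetrachloroethylene and bromide. The closest known reaction types are the fluoride-induced O-arylation of phenols with 2-silylaryl triflates and three-component aryne couplings in which the aryl anion formed by addition of a heteroatom nucleophile is intercepted by a halogen-transfer reagent. No ring is closed and no stereocentre is formed. The step needs O- over C-arylation, which the substituted ortho and para carbons of 10 (OMe, Br, Br) ensure, and bromination over protonation, which the excess of 11 and the ethereal, proton-free medium should secure. It also needs attack para rather than meta to the ring bromine, which is favoured only modestly by inductive stabilisation of the carbanion developing meta to that bromine, so the regioisomeric ether is expected as a minor product to be removed by chromatography or crystallisation. The aryl bromides are inert without a transition metal, and any bromine transferred to 10 should give an ipso-bromodienone that is itself a bromine donor and returns the phenoxide.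

Compound list
1 | 4-bromo-2-iodophenol | Oc1ccc(Br)cc1I | starting material
2 | (4-bromo-2-iodophenoxy)trimethylsilane | C[Si](C)(C)Oc1ccc(Br)cc1I | intermediate
3 | [5-bromo-2-(trimethylsilyloxy)phenyl]lithium | C[Si](C)(C)Oc1ccc(Br)cc1[Li] | intermediate
4 | lithium 4-bromo-2-(trimethylsilyl)phenoxide | C[Si](C)(C)c1cc(Br)ccc1[O-].[Li+] | intermediate
5 | 4-bromo-2-(trimethylsilyl)phenol | C[Si](C)(C)c1cc(Br)ccc1O | intermediate
6 | 4-bromo-2-(trimethylsilyl)phenyl trifluoromethanesulfonate | C[Si](C)(C)c1cc(Br)ccc1OS(=O)(=O)C(F)(F)F | intermediate
7 | guaiacol (2-methoxyphenol) | COc1ccccc1O | starting material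
8 | 4-bromo-2-methoxyphenol | COc1cc(Br)ccc1O | intermediate
9 | 2,4-dibromo-6-methoxyphenol | COc1cc(Br)cc(Br)c1O | intermediate
10 | cesium 2,4-dibromo-6-methoxyphenoxide | COc1cc(Br)cc(Br)c1[O-].[Cs+] | intermediate
11 | 1,2-dibromo-1,1,2,2-tetrachloroethane | ClC(Cl)(Br)C(Cl)(Cl)Br | starting material
12 | 4-bromobenzyne (4-bromo-1,2-didehydrobenzene) | BrC1=CC#CC=C1 | intermediate
13 | [5-bromo-2-(2,4-dibromo-6-methoxyphenoxy)phenyl]cesium | COc1cc(Br)cc(Br)c1OC1=[C-]C=C(Br)C=C1.[Cs+] | intermediate
14 | 2,4-dibromo-1-(2,4-dibromo-6-methoxyphenoxy)benzene | COc1cc(Br)cc(Br)c1Oc1ccc(Br)cc1Br | target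

Total step count: 7
Longest linear sequence: 4 steps (1 → 2 → 5 → 6 → 14; the branch 7 → 8 → 9 → 10 → 14 is equally long)

Steps most likely to fail

1. Step 7. The oxygen nucleophile may attack the unsymmetrical aryne with poor site selectivity, and protonation of the aryl anion may compete with bromine transfer. The fallback is the known O-arylation of phenoxides with diaryliodonium salts. It sets out from 10, which is heated in DMF at 80 °C with bis(2,4-dibromophenyl)iodonium chloride F1. F1 is prepared separately from 1,3-dibromobenzene and iodosyl sulfate (I2 and KIO3 in concentrated H2SO4), then precipitated with NaCl. Ligand coupling at trivalent iodine transfers an intact 2,4-dibromophenyl group to oxygen, so the positions of both bromines are fixed beforehand and no regioisomer can arise. The fallback comes back to the route at 14.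

2. Step 2. Bromine–lithium exchange or metal scrambling between the two halogen positions may compete with the iodine-selective exchange, and the silyl migration may stall. The fallback replaces the intramolecular shift by intermolecular C-silylation of an arylmagnesium. It sets out from 1, which is silylated with TBSCl and imidazole in DMF to give tert-butyl(4-bromo-2-iodophenoxy)dimethylsilane F2. Iodine–magnesium exchange with i-PrMgCl·LiCl in THF at −40 °C, which leaves aryl bromides alone at this temperature, gives [5-bromo-2-(tert-butyldimethylsilyloxy)phenyl]magnesium chloride F3. Quenching with Me3SiCl on warming to rt gives tert-butyl[4-bromo-2-(trimethylsilyl)phenoxy]dimethylsilane F4. Bu4NF in THF at 0 °C then cleaves only the phenolic silyl ether, and the fallback comes back to the route at 5.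

3. Step 5. The second bromination may drift to the carbon para to the methoxy group or run on to a tribromide. The fallback reverses the order of the two brominations, so that the last one takes place at the most activated open position. It sets out from 7, which is brominated ortho to the hydroxyl with t-BuNH2 and Br2 in toluene at −78 °C to give 2-bromo-6-methoxyphenol F5. Bu4NBr3 in CH2Cl2/MeOH at rt then brominates para to the hydroxyl, and the fallback comes back to the route at 9.

Further compounds
F1 | step 7 | bis(2,4-dibromophenyl)iodonium chloride | Brc1ccc([I+]c2ccc(Br)cc2Br)c(Br)c1.[Cl-]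
F2 | step 2 | tert-butyl(4-bromo-2-iodophenoxy)dimethylsilane | CC(C)(C)[Si](C)(C)Oc1ccc(Br)cc1I
F3 | step 2 | [5-bromo-2-(tert-butyldimethylsilyloxy)phenyl]magnesium chloride | CC(C)(C)[Si](C)(C)Oc1ccc(Br)cc1[Mg]Cl
F4 | step 2 | tert-butyl[4-bromo-2-(trimethylsilyl)phenoxy]dimethylsilane | CC(C)(C)[Si](C)(C)Oc1ccc(Br)cc1[Si](C)(C)C
F5 | step 5 | 2-bromo-6-methoxyphenol | COc1cccc(Br)c1O
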